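Labels: B is the central naphthol, A the outer naphthol on B-C2, C the outer naphthol on B-C4. Each unit is numbered with OH on C1 and OMe on C8.
Enabling feature: the phenol ring of A carries only OH (A-C1) and aryl B (A-C2), A-C3 and A-C4 are CH, and OMe sits peri on A-C8. A-C1, A-C4 and the anisole ring therefore map onto a 2-methoxy-6-methylbenzoate, and A-C2/A-C3 map onto a vinyl group held on B-C2 whose sulfonyl substituent leaves on aromatisation.
Cuts, in order: the two O-benzyl bonds; A-C3/A-C4 and A-C1/A-C2 (annulation); the C=CH2 and C-S bonds of the vinyl sulfone, back to a B-C2 aldehyde; the biaryl bond B-C4/C-C2 (Suzuki-Miyaura).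
Forward: the B and C naphthalenes come ready-made from naphthalene-1,8-diol (para-bromination and ortho-formylation for B, ortho-bromination and borylation for C). They are joined, the aldehyde is elaborated to the 1-(phenylsulfonyl)vinyl group, and the phenol ring of A is the only ring built.
Stereochemistry: none to set. The target has no stereocentre, and the one sp3 centre that arises during the annulation disappears on aromatisation.

Key step: step 13

Assumption: the target SMILES carries no axial descriptor, and each ring at either biaryl axis has at most one ortho hydroxyl beside hydrogen or a peri C-H. Both axes are therefore treated as freely rotating and the compound as one achiral species.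

Step 1
Reactants: 1 naphthalene-1,8-diol
Product: 2 8-methoxynaphthalen-1-ol
Conditions: MeI (1.05 equiv), K2CO3, acetone, reflux
Reagents that add atoms: methyl iodide, CI
Why: Williamson ether synthesis; once one oxygen is methylated the remaining OH is held in a peri hydrogen bond to the new OMe and is deprotonated far less readily, so one equivalent of MeI should stop at the monoether.

Step 2
Reactants: 2 8-methoxynaphthalen-1-ol
Product: 3 4-bromo-8-methoxynaphthalen-1-ol
Conditions: NBS (1.0 equiv), MeCN, -20 to 0 °C, dark
Reagents that add atoms: N-bromosuccinimide, O=C1CCC(=O)N1Br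
Why: Electrophilic aromatic bromination; the free naphthol ring is much more nucleophilic than the anisole ring and NBS in polar MeCN favours the para position C4, while any ortho isomer is not wasted because it is the product of step 5.

Step 3
Reactants: 3 4-bromo-8-methoxynaphthalen-1-ol
Product: 4 4-bromo-1-hydroxy-8-methoxy-2-naphthaldehyde
Conditions: MgCl2, Et3N, (CH2O)n, MeCN, reflux; 1 M HCl work-up
Reagents that add atoms: paraformaldehyde (reacts as formaldehyde), C=O
Why: Casnati-Skattebøl ortho-formylation; magnesium bound to the naphthoxide oxygen delivers formaldehyde only to the adjacent C2 (C4 is blocked by bromine), a second formaldehyde takes up the hydride to reach the aldehyde level, and the aryl bromide is inert.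

Step 4
Reactants: 4 4-bromo-1-hydroxy-8-methoxy-2-naphthaldehyde; 5 benzyl bromide
Product: 6 1-(benzyloxy)-4-bromo-8-methoxy-2-naphthaldehyde
Conditions: K2CO3, DMF, 60 °C
Reagents that add atoms: none
Why: Williamson benzylation; carbonate in DMF opens the chelated OH and the naphthoxide displaces bromide from 5 by SN2, which removes the acidic proton before the coupling and carbanion steps.

Step 5
Reactants: 2 8-methoxynaphthalen-1-ol
Product: 7 2-bromo-8-methoxynaphthalen-1-ol
Conditions: NBS (1.0 equiv), i-Pr2NH (10 mol %), CH2Cl2, 0 °C to rt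
Reagents that add atoms: N-bromosuccinimide, O=C1CCC(=O)N1Br
Why: Amine-catalysed ortho-bromination of phenols; the N-bromoamine made from NBS and i-Pr2NH is hydrogen-bonded to the OH and passes bromine to the neighbouring C2 in a non-polar solvent that disfavours para attack.

Step 6
Reactants: 7 2-bromo-8-methoxynaphthalen-1-ol; 5 benzyl bromide
Product: 8 1-(benzyloxy)-2-bromo-8-methoxynaphthalene
Conditions: K2CO3, DMF, rt to 50 °C
Reagents that add atoms: none
Why: Williamson benzylation of the naphthoxide by SN2 on 5; the aryl bromide and the methyl ether do not react under carbonate conditions.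

Step 7
Reactants: 8 1-(benzyloxy)-2-bromo-8-methoxynaphthalene
Product: 9 2-[1-(benzyloxy)-8-methoxynaphthalen-2-yl]-4,4,5,5-tetramethyl-1,3,2-dioxaborolane
Conditions: B2pin2, Pd(dppf)Cl2 (5 mol %), KOAc, 1,4-dioxane, 90 °C
Reagents that add atoms: bis(pinacolato)diboron, CC1(C)OB(OC1(C)C)B2OC(C)(C)C(C)(C)O2
Why: Miyaura borylation; zerovalent palladium inserts into the C-Br bond, acetate assists transmetalation from B2pin2 and reductive elimination gives the aryl boronate without a strong base that could attack the benzyl ether.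

Step 8
Reactants: 6 1-(benzyloxy)-4-bromo-8-methoxy-2-naphthaldehyde; 9 2-[1-(benzyloxy)-8-methoxynaphthalen-2-yl]-4,4,5,5-tetramethyl-1,3,2-dioxaborolane
Product: 10 1-(benzyloxy)-4-[1-(benzyloxy)-8-methoxynaphthalen-2-yl]-8-methoxy-2-naphthaldehyde
Conditions: Pd(OAc)2 (5 mol %), SPhos (10 mol %), K3PO4, toluene-H2O, 90 °C
Reagents that add atoms: none
Why: Suzuki-Miyaura coupling forms the bond B-C4 to C-C2; the bulky electron-rich biaryl phosphine copes with the peri-hindered bromide and the ortho-alkoxy boronate, and the aldehyde and ethers are spectators.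

Step 9
Reactants: 10 1-(benzyloxy)-4-[1-(benzyloxy)-8-methoxynaphthalen-2-yl]-8-methoxy-2-naphthaldehyde
Product: 11 {1-(benzyloxy)-4-[1-(benzyloxy)-8-methoxynaphthalen-2-yl]-8-methoxynaphthalen-2-yl}methanol
Conditions: NaBH4, THF-MeOH, 0 °C
Reagents that add atoms: none
Why: Borohydride reduction of an aromatic aldehyde; nothing else in 10 is reducible by NaBH4.

Step 10
Reactants: 11 {1-(benzyloxy)-4-[1-(benzyloxy)-8-methoxynaphthalen-2-yl]-8-methoxynaphthalen-2-yl}methanol
Product: 12 1-(benzyloxy)-4-[1-(benzyloxy)-8-methoxynaphthalen-2-yl]-2-(chloromethyl)-8-methoxynaphthalene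
Conditions: SOCl2, pyridine, CH2Cl2, 0 °C; used without storage
Reagents that add atoms: thionyl chloride, O=S(Cl)Cl
Why: Deoxychlorination of an activated benzylic alcohol with SOCl2; pyridine takes up the HCl so that the electron-rich naphthalenes are not exposed to acid together with a reactive benzylic halide.

Step 11
Reactants: 12 1-(benzyloxy)-4-[1-(benzyloxy)-8-methoxynaphthalen-2-yl]-2-(chloromethyl)-8-methoxynaphthalene; 13 sodium benzenesulfinate
Product: 14 1-(benzyloxy)-4-[1-(benzyloxy)-8-methoxynaphthalen-2-yl]-8-methoxy-2-[(phenylsulfonyl)methyl]naphthalene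
Conditions: n-Bu4NI (10 mol %), DMF, rt to 50 °C
Reagents that add atoms: none
Why: SN2 S-alkylation of the ambident sulfinate by a soft benzylic halide in a dipolar aprotic solvent should give the sulfone rather than the sulfinate ester.

Step 12
Reactants: 14 1-(benzyloxy)-4-[1-(benzyloxy)-8-methoxynaphthalen-2-yl]-8-methoxy-2-[(phenylsulfonyl)methyl]naphthalene
Product: 16 1-(benzyloxy)-4-[1-(benzyloxy)-8-methoxynaphthalen-2-yl]-8-methoxy-2-[1-(phenylsulfonyl)vinyl]naphthalene, via Mannich base 15 (not isolated)
Conditions: CH2(NMe2)2, Ac2O, DMF, 60 °C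
Reagents that add atoms: N,N,N',N'-tetramethylmethanediamine, CN(C)CN(C)C
Why: Mannich-type alpha-methylenation of a benzylic sulfone; the iminium acetate generated from the aminal and Ac2O aminomethylates the acidic ArCH2SO2 position to 15, which loses dimethylamine by E1cB under the same conditions.

Step 13
Reactants: 16 1-(benzyloxy)-4-[1-(benzyloxy)-8-methoxynaphthalen-2-yl]-8-methoxy-2-[1-(phenylsulfonyl)vinyl]naphthalene; 17 methyl 2-methoxy-6-methylbenzoate
Product: 22 2-{1-(benzyloxy)-4-[1-(benzyloxy)-8-methoxynaphthalen-2-yl]-8-methoxynaphthalen-2-yl}-8-methoxynaphthalen-1-ol, via lithiated toluate 18 (not isolated), via sulfonyl carbanion 19 (not isolated), via keto sulfone 20 (not isolated), via dienone 21 (not isolated)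
Conditions: 17 (2 equiv), LiN(i-Pr)2 (LDA, 2 equiv), THF, -78 °C; slow addition of 16, -78 to 0 °C; then KOt-Bu (3 equiv), 0 to 45 °C; 1 M HCl
Reagents that add atoms: none
Why: Proposed new method: benzylic lithium 18 should add to the unhindered CH2 terminus of 16 (bond A-C4 to A-C3) to give carbanion 19, stabilised by the sulfonyl group and by ring B, and 19 should then acylate itself on the adjacent methyl ester (bond A-C2 to A-C1) in a 6-exo-trig Claisen closure that forms the only new ring and gives keto sulfone 20. Because 20 has no enolisable hydrogen this closure is reversible, and because A-C3-H is not acidified an E1cB path is closed, so sulfinate loss is driven deliberately with added KOt-Bu as an anti E2 elimination from the half-chair with a pseudoaxial C-S bond, helped by strain release at the crowded quaternary carbon and by overlap of the breaking bond with the carbonyl group. Dienone 21 then tautomerises to the naphtholate, an irreversible sink that pulls the earlier equilibria forward. The closest known reaction types are the Staunton-Weinreb Michael-Dieckmann annulation of toluate anions with enones and alpha-substituted acrylates, the acylation of sulfonyl carbanions by esters, and the alkoxide-induced dehydrosulfonylation of tertiary sulfones; the new element is a vinyl sulfone as acceptor and alkyne equivalent. The selectivity needed is regiochemical (ring B on A-C2, not A-C3) and follows from the acceptor itself, since attack can occur only at the CH2 end beta to sulfur and the charge, and with it the new bond to the ester carbon, falls on the carbon that already carries ring B, while the benzoate brings the peri OH/OMe pattern with it. The one stereocentre created (A-C2 of 20, racemic) is erased on aromatisation, slow addition of 16 to excess 18 suppresses anionic oligomerisation of the acceptor, and the benzyl and methyl ethers are inert to the bases used.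

Step 14
Reactants: 22 2-{1-(benzyloxy)-4-[1-(benzyloxy)-8-methoxynaphthalen-2-yl]-8-methoxynaphthalen-2-yl}-8-methoxynaphthalen-1-ol
Product: 23 2-[1-hydroxy-4-(1-hydroxy-8-methoxynaphthalen-2-yl)-8-methoxynaphthalen-2-yl]-8-methoxynaphthalen-1-ol (CNP0482979.0)
Conditions: H2 (1 atm), 10% Pd/C, EtOAc-MeOH, rt; work-up under argon
Reagents that add atoms: none
Why: Catalytic hydrogenolysis of aryl benzyl ethers cleaves both O-CH2Ph bonds under neutral conditions that leave the methyl ethers and the naphthalene rings intact, and exclusion of air guards the electron-rich trinaphthol against oxidative coupling.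

Compound list
1 | naphthalene-1,8-diol | Oc1cccc2cccc(O)c12 | starting material
2 | 8-methoxynaphthalen-1-ol | COc1cccc2cccc(O)c12 | intermediate
3 | 4-bromo-8-methoxynaphthalen-1-ol | COc1cccc2c(Br)ccc(O)c12 | intermediate
4 | 4-bromo-1-hydroxy-8-methoxy-2-naphthaldehyde | COc1cccc2c(Br)cc(C=O)c(O)c12 | intermediate
5 | benzyl bromide | BrCc1ccccc1 | starting material
6 | 1-(benzyloxy)-4-bromo-8-methoxy-2-naphthaldehyde | COc1cccc2c(Br)cc(C=O)c(OCc3ccccc3)c12 | intermediate
7 | 2-bromo-8-methoxynaphthalen-1-ol | COc1cccc2ccc(Br)c(O)c12 | intermediate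
8 | 1-(benzyloxy)-2-bromo-8-methoxynaphthalene | COc1cccc2ccc(Br)c(OCc3ccccc3)c12 | intermediate
9 | 2-[1-(benzyloxy)-8-methoxynaphthalen-2-yl]-4,4,5,5-tetramethyl-1,3,2-dioxaborolane | COc1cccc2ccc(B3OC(C)(C)C(C)(C)O3)c(OCc4ccccc4)c12 | intermediate
10 | 1-(benzyloxy)-4-[1-(benzyloxy)-8-methoxynaphthalen-2-yl]-8-methoxy-2-naphthaldehyde | COc1cccc2c(-c3ccc4cccc(OC)c4c3OCc5ccccc5)cc(C=O)c(OCc6ccccc6)c12 | intermediate
11 | {1-(benzyloxy)-4-[1-(benzyloxy)-8-methoxynaphthalen-2-yl]-8-methoxynaphthalen-2-yl}methanol | COc1cccc2c(-c3ccc4cccc(OC)c4c3OCc5ccccc5)cc(CO)c(OCc6ccccc6)c12 | intermediate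
12 | 1-(benzyloxy)-4-[1-(benzyloxy)-8-methoxynaphthalen-2-yl]-2-(chloromethyl)-8-methoxynaphthalene | COc1cccc2c(-c3ccc4cccc(OC)c4c3OCc5ccccc5)cc(CCl)c(OCc6ccccc6)c12 | intermediate
13 | sodium benzenesulfinate | [Na+].[O-]S(=O)c1ccccc1 | starting material
14 | 1-(benzyloxy)-4-[1-(benzyloxy)-8-methoxynaphthalen-2-yl]-8-methoxy-2-[(phenylsulfonyl)methyl]naphthalene | COc1cccc2c(-c3ccc4cccc(OC)c4c3OCc5ccccc5)cc(CS(=O)(=O)c6ccccc6)c(OCc7ccccc7)c12 | intermediate
15 | Mannich base, 2-{1-(benzyloxy)-4-[1-(benzyloxy)-8-methoxynaphthalen-2-yl]-8-methoxynaphthalen-2-yl}-N,N-dimethyl-2-(phenylsulfonyl)ethanamine (racemic) | COc1cccc2c(-c3ccc4cccc(OC)c4c3OCc5ccccc5)cc(C(CN(C)C)S(=O)(=O)c6ccccc6)c(OCc7ccccc7)c12 | intermediate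
16 | 1-(benzyloxy)-4-[1-(benzyloxy)-8-methoxynaphthalen-2-yl]-8-methoxy-2-[1-(phenylsulfonyl)vinyl]naphthalene | C=C(S(=O)(=O)c1ccccc1)c2cc(-c4ccc5cccc(OC)c5c4OCc6ccccc6)c3cccc(OC)c3c2OCc7ccccc7 | intermediate
17 | methyl 2-methoxy-6-methylbenzoate | COC(=O)c1c(C)cccc1OC | starting material
18 | lithiated toluate, methyl 2-(lithiomethyl)-6-methoxybenzoate | COC(=O)c1c(C[Li])cccc1OC | intermediate
19 | sulfonyl carbanion, methyl 2-[3-lithio-3-(phenylsulfonyl)-3-aryl-propyl]-6-methoxybenzoate (aryl = the dibenzylated B-C unit bound through B-C2) | COC(=O)c1c(CCC([Li])(S(=O)(=O)c2ccccc2)c3cc(-c4ccc5cccc(OC)c5c4OCc6ccccc6)c7cccc(OC)c7c3OCc8ccccc8)cccc1OC | intermediate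
20 | keto sulfone, 2-aryl-8-methoxy-2-(phenylsulfonyl)-3,4-dihydronaphthalen-1(2H)-one (aryl as in 19, racemic) | COc1cccc2CCC(S(=O)(=O)c3ccccc3)(C(=O)c12)c4cc(-c5ccc6cccc(OC)c6c5OCc7ccccc7)c8cccc(OC)c8c4OCc9ccccc9 | intermediate
21 | dienone, 2-aryl-8-methoxynaphthalen-1(4H)-one (aryl as in 19) | COc1cccc2CC=C(C(=O)c12)c3cc(-c4ccc5cccc(OC)c5c4OCc6ccccc6)c7cccc(OC)c7c3OCc8ccccc8 | intermediate
22 | 2-{1-(benzyloxy)-4-[1-(benzyloxy)-8-methoxynaphthalen-2-yl]-8-methoxynaphthalen-2-yl}-8-methoxynaphthalen-1-ol | COc1cccc2ccc(-c3cc(-c4ccc5cccc(OC)c5c4OCc6ccccc6)c7cccc(OC)c7c3OCc8ccccc8)c(O)c12 | intermediate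
23 | 2-[1-hydroxy-4-(1-hydroxy-8-methoxynaphthalen-2-yl)-8-methoxynaphthalen-2-yl]-8-methoxynaphthalen-1-ol (CNP0482979.0) | COc1cccc2ccc(-c3cc(-c4ccc5cccc(OC)c5c4O)c4cccc(OC)c4c3O)c(O)c12 | target

Total step count: 14.
Longest linear sequence: 11 steps (1, 2, 3, 4, 8, 9, 10, 11, 12, 13, 14). The boronate arm (1, 5, 6, 7, then 8 to 14) is equally long.

Steps most likely to fail

1. Step 13 (the new method). Three processes could defeat it.
- The sequence may stall after conjugate addition, because closure on the doubly ortho-substituted ester is reversible.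
- Sulfinate loss may be slow for lack of an acidified hydrogen.
- The acceptor may be consumed by anionic oligomerisation.

The fallback uses only known chemistry and brings ring A in ready-made by cross-coupling, which is possible because A and C are the same 2-naphthyl fragment. It sets out from 2 (with 5 and 9). Exhaustive bromination with NBS (2 equiv, MeCN) should give 2,4-dibromo-8-methoxynaphthalen-1-ol F1. Williamson benzylation with 5 (K2CO3, DMF) then gives 1-(benzyloxy)-2,4-dibromo-8-methoxynaphthalene F2. A twofold Suzuki-Miyaura coupling with 9 (Pd(OAc)2, SPhos, K3PO4, toluene-H2O) gives the tribenzyl ether of the target F3. Hydrogenolysis (H2, Pd/C) comes back to the route at 23.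

2. Step 5. Ortho selectivity may erode because the OH is tied up in the peri hydrogen bond, which would open the way to para attack and double bromination. The fallback replaces electrophilic substitution by directed ortho-metalation. It sets out from 2. NaH and MOMCl in THF give 1-methoxy-8-(methoxymethoxy)naphthalene F4. n-BuLi and TMEDA in Et2O at 0 °C lithiate next to the stronger directing group to give 2-lithio-8-methoxy-1-(methoxymethoxy)naphthalene F5. A quench with BrCH2CH2Br gives 2-bromo-8-methoxy-1-(methoxymethoxy)naphthalene F6, and HCl in MeOH removes the acetal. The fallback comes back to the route at 7.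

3. Step 12. Aminomethylation may be incomplete at a moderately acidic benzylic position crowded by the ortho benzyloxy group, and liberated amine may add back to the product. The fallback replaces the Mannich route by hydroxymethylation and dehydration. It sets out from 14. n-BuLi in THF at -78 °C gives the alpha-lithio sulfone F7. Monomeric formaldehyde converts it into the 2-aryl-2-(phenylsulfonyl)ethanol F8. MsCl and Et3N in CH2Cl2 give the mesylate F9, which undergoes E1cB elimination with excess Et3N or DBU. The fallback comes back to the route at 16.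

Further compounds
F1 | step 13 | 2,4-dibromo-8-methoxynaphthalen-1-ol | COc1cccc2c(Br)cc(Br)c(O)c12
F2 | step 13 | 1-(benzyloxy)-2,4-dibromo-8-methoxynaphthalene | COc1cccc2c(Br)cc(Br)c(OCc3ccccc3)c12
F3 | step 13 | tribenzyl ether of the target | COc1cccc2ccc(-c3cc(-c4ccc5cccc(OC)c5c4OCc6ccccc6)c7cccc(OC)c7c3OCc8ccccc8)c(OCc9ccccc9)c12
F4 | step 5 | 1-methoxy-8-(methoxymethoxy)naphthalene | COCOc1cccc2cccc(OC)c12
F5 | step 5 | 2-lithio-8-methoxy-1-(methoxymethoxy)naphthalene | COCOc1c([Li])ccc2cccc(OC)c12
F6 | step 5 | 2-bromo-8-methoxy-1-(methoxymethoxy)naphthalene | COCOc1c(Br)ccc2cccc(OC)c12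
F7 | step 12 | alpha-lithio sulfone derived from 14 | COc1cccc2c(-c3ccc4cccc(OC)c4c3OCc5ccccc5)cc(C([Li])S(=O)(=O)c6ccccc6)c(OCc7ccccc7)c12
F8 | step 12 | 2-{1-(benzyloxy)-4-[1-(benzyloxy)-8-methoxynaphthalen-2-yl]-8-methoxynaphthalen-2-yl}-2-(phenylsulfonyl)ethanol (racemic) | COc1cccc2c(-c3ccc4cccc(OC)c4c3OCc5ccccc5)cc(C(CO)S(=O)(=O)c6ccccc6)c(OCc7ccccc7)c12
F9 | step 12 | methanesulfonate of F8 (racemic) | COc1cccc2c(-c3ccc4cccc(OC)c4c3OCc5ccccc5)cc(C(COS(C)(=O)=O)S(=O)(=O)c6ccccc6)c(OCc7ccccc7)c12
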